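## Retrosynthetic overview

1. The CHO group of trisindolal is traced back, through the primary carbinol, to an ethyl ester on C2 of ring A (the 2-formylindole).
2. Structural feature: in ring A, C2 (bearing the formyl carbon) and C3 (bearing the bis(indol-3-yl)methyl group) are neighbouring sp2 carbons, and each can be read as a former carbonyl carbon. Cutting C2=C3 reductively gives an aryl ketone (C3) and the amide C=O of an ethyl oxamate on the ortho nitrogen (C2).
3. The oxamate comes from the 2-aminophenyl ketone and ethyl chlorooxoacetate. The nitrogen is carried as a nitro group until the glyoxal chemistry is over, so it cannot cyclise onto the 1,2-dicarbonyl unit.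
4. The C(=O)–CH(indolyl)2 unit comes from 2-nitrophenylglyoxal (oxidation of 2'-nitroacetophenone) and two molecules of indole.
5. Ring order: the benzene ring of ring A and the two outer indoles (rings B and C) are bought intact. The only ring built is the pyrrole ring of ring A, in step 5.

Key step: step 5

Remark: the arylglyoxal from step 1 is drawn as the free aldehyde. It is normally handled as its hydrate, which reacts the same way in step 2.

## Route

Step 1
Reactants: 1 2'-nitroacetophenone
Product: 2 2-(2-nitrophenyl)-2-oxoacetaldehyde (2-nitrophenylglyoxal)
Conditions: SeO2 (1.2 equiv), wet 1,4-dioxane, reflux; hot filtration through Celite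
Reagents that add atoms: selenium dioxide, O=[Se]=O
Why: Riley oxidation, in which SeO2 attacks the enol of the methyl ketone and, after a [2,3]-shift and loss of selenium and water, converts the only enolisable position (the CH3 group) into the aldehyde while the nitroarene stays inert.

Step 2
Reactants: 2 2-(2-nitrophenyl)-2-oxoacetaldehyde; 3 indole (2 equiv)
Product: 5 2,2-bis(1H-indol-3-yl)-1-(2-nitrophenyl)ethan-1-one, via indolyl carbinol 4 (not isolated)
Conditions: p-TsOH·H2O (10 mol %), MeCN, rt; product recrystallised
Reagents that add atoms: indole (3), c1ccc2[nH]ccc2c1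
Why: Acid-catalysed double Friedel–Crafts condensation of the bis(indolyl)methane type, well known for arylglyoxals: indole C3 adds to the more electrophilic aldehyde carbon to give 4, acid ionises its hydroxyl group with help from the indole nitrogen, and a second indole C3 captures the cation, so both indoles end on the former CHO carbon (two identical groups, no stereocentre) and the ketone stays free.

Step 3
Reactants: 5 2,2-bis(1H-indol-3-yl)-1-(2-nitrophenyl)ethan-1-one
Product: 6 1-(2-aminophenyl)-2,2-bis(1H-indol-3-yl)ethan-1-one
Conditions: H2 (1 atm), 10% Pd/C, EtOAc–EtOH, rt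
Reagents that add atoms: none
Why: Catalytic hydrogenation of a nitroarene to the aniline under neutral conditions, in which the indoles and the hindered aryl ketone (a vinylogous amide once the amine is present) should not be reduced at 1 atm and no acid is present to cleave the bis(indolyl)methyl group.

Step 4
Reactants: 6 1-(2-aminophenyl)-2,2-bis(1H-indol-3-yl)ethan-1-one; 7 ethyl chlorooxoacetate
Product: 8 ethyl 2-{[2-(2,2-bis(1H-indol-3-yl)acetyl)phenyl]amino}-2-oxoacetate
Conditions: pyridine (1.5 equiv), THF, 0 °C to rt
Reagents that add atoms: ethyl chlorooxoacetate (7), CCOC(=O)C(=O)Cl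
Why: N-acylation of an aniline with an acid chloride (Schotten–Baumann type, pyridine as HCl scavenger), selective because the primary aryl amine is the only good nucleophile, the indole N–H groups are not acylated without deprotonation, both indole C3 positions are blocked, and the acid chloride end of 7 is far more reactive than its ester end.

Step 5
Reactants: 8 ethyl 2-{[2-(2,2-bis(1H-indol-3-yl)acetyl)phenyl]amino}-2-oxoacetate
Product: 10 ethyl 3-[bis(1H-indol-3-yl)methyl]-1H-indole-2-carboxylate, via titanium indoline-2,3-diolate 9 (not isolated)
Conditions: TiCl3 (4 equiv), Zn dust (8 equiv), DME, reflux, Ar; then 10% aq. K2CO3, Celite filtration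
Reagents that add atoms: none
Why: Zn reduces TiCl3 to low-valent (formally divalent) titanium, which transfers electrons to the aryl ketone of 8, the most easily reduced carbonyl group, giving a titanium-bound ketyl or dianion at the future C3. This carbon attacks the neighbouring amide carbonyl carbon (future C2) in a 5-exo-trig closure that forms the C2–C3 bond and the pyrrole ring of ring A as the cis diolate 9, and a second two-electron deoxygenation, driven by the strong Ti–O bond and by aromatisation, removes both oxygens and leaves the C2=C3 double bond of 10. The reaction type is the Fürstner indole synthesis (intramolecular McMurry-type oxo-amide coupling in its one-pot TiCl3/Zn form), which is established for N-(2-acylphenyl)oxamates giving indole-2-carboxylates and for bulky C3 substituents. No stereocentre remains, since the two carbinol centres of 9 are erased in the same operation and the bis(indolyl)methyl carbon bears two identical indolyl groups. The step needs ketone–amide coupling rather than ketone–ester coupling (a six-membered ring), ester reduction, plain ketone reduction or intermolecular pinacol coupling, and this is secured by the ortho-anilide geometry, which holds the amide carbon next to the ketyl carbon with both oxygens on titanium, together with moderate dilution. The medium is aprotic with no added Brønsted acid, the excess reagent covers the acidic N–H groups, and the basic carbonate work-up removes the Lewis acidic titanium and zinc salts before they can damage the acid-sensitive tris(indolyl)methane.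

Step 6
Reactants: 10 ethyl 3-[bis(1H-indol-3-yl)methyl]-1H-indole-2-carboxylate
Product: 11 {3-[bis(1H-indol-3-yl)methyl]-1H-indol-2-yl}methanol
Conditions: LiAlH4 (5 equiv), THF, 0 °C to rt; Na2SO4·10H2O quench, filtration; crude used directly
Reagents that add atoms: none
Why: Hydride reduction of an ester to the primary alcohol, standard for indole-2-carboxylates, in which the three indole N–H groups are only deprotonated (hence the excess), nothing else is reducible, the low temperature prevents over-reduction to the 2-methylindole, and the non-acidic quench protects the acid-labile indol-2-ylmethanol.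

Step 7
Reactants: 11 {3-[bis(1H-indol-3-yl)methyl]-1H-indol-2-yl}methanol
Product: 12 trisindolal, 3-[bis(1H-indol-3-yl)methyl]-1H-indole-2-carbaldehyde
Conditions: activated MnO2 (15 equiv), acetone, rt; Celite filtration
Reagents that add atoms: none
Why: Selective MnO2 oxidation of an activated (indol-2-yl, benzylic-type) carbinol under neutral heterogeneous conditions, a standard route to indole-2-carbaldehydes that stops at the aldehyde and should be much faster than attack on the hindered triarylmethane C–H or on the indole rings.

## Compound list

1 | 2'-nitroacetophenone | CC(=O)c1ccccc1[N+](=O)[O-] | starting material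
2 | 2-(2-nitrophenyl)-2-oxoacetaldehyde | O=CC(=O)c1ccccc1[N+](=O)[O-] | intermediate
3 | indole | c1ccc2[nH]ccc2c1 | starting material
4 | 2-hydroxy-2-(1H-indol-3-yl)-1-(2-nitrophenyl)ethan-1-one (racemic, not isolated) | OC(C(=O)c1ccccc1[N+](=O)[O-])c1c[nH]c2ccccc12 | intermediate
5 | 2,2-bis(1H-indol-3-yl)-1-(2-nitrophenyl)ethan-1-one | O=C(c1ccccc1[N+](=O)[O-])C(c1c[nH]c2ccccc12)c1c[nH]c2ccccc12 | intermediate
6 | 1-(2-aminophenyl)-2,2-bis(1H-indol-3-yl)ethan-1-one | Nc1ccccc1C(=O)C(c1c[nH]c2ccccc12)c1c[nH]c2ccccc12 | intermediate
7 | ethyl chlorooxoacetate | CCOC(=O)C(=O)Cl | starting material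
8 | ethyl 2-{[2-(2,2-bis(1H-indol-3-yl)acetyl)phenyl]amino}-2-oxoacetate | CCOC(=O)C(=O)Nc1ccccc1C(=O)C(c1c[nH]c2ccccc12)c1c[nH]c2ccccc12 | intermediate
9 | dichlorotitanium chelate of ethyl 3-[bis(1H-indol-3-yl)methyl]-2,3-dihydroxyindoline-2-carboxylate (cis ring fusion, racemic, one enantiomer drawn, not isolated) | CCOC(=O)[C@]12Nc3ccccc3[C@]1(O[Ti](Cl)(Cl)O2)C(c1c[nH]c2ccccc12)c1c[nH]c2ccccc12 | intermediate
10 | ethyl 3-[bis(1H-indol-3-yl)methyl]-1H-indole-2-carboxylate | CCOC(=O)c1[nH]c2ccccc2c1C(c1c[nH]c2ccccc12)c1c[nH]c2ccccc12 | intermediate
11 | {3-[bis(1H-indol-3-yl)methyl]-1H-indol-2-yl}methanol | OCc1[nH]c2ccccc2c1C(c1c[nH]c2ccccc12)c1c[nH]c2ccccc12 | intermediate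
12 | trisindolal (achiral) | O=Cc1[nH]c2ccccc2c1C(c1c[nH]c2ccccc12)c1c[nH]c2ccccc12 | target

## Step count and risks

Total step count: 7
Longest linear sequence: 7 steps (from 1 to 12)

**Step 5.**
- What may go wrong: hot TiCl3 and ZnCl2 could trigger Lewis acid induced loss or scrambling of indolyl groups at the bis(indolyl)methyl carbon. Coupling at the crowded ketone could also stall, so that plain reduction of the ketone takes over.
- Fallback: it sets out from indole 3 and returns at 10. Ring A is bought intact and the outer indoles are attached last.
- Bought ethyl 1H-indole-2-carboxylate F1 would be formylated at C3 by a Vilsmeier–Haack reaction (POCl3, DMF, then aq. NaOAc) to ethyl 3-formyl-1H-indole-2-carboxylate F2.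
- Condensation of F2 with two equivalents of 3 under p-TsOH catalysis in MeCN uses the same bis(indolyl)methane chemistry as step 2. It would run through ethyl 3-[hydroxy(1H-indol-3-yl)methyl]-1H-indole-2-carboxylate F3 (not isolated) to 10.

**Step 6.**
- What may go wrong: traces of acid could ionise the indol-2-ylmethanol, and C2 of a neighbouring indole ring could then capture the cation in a six-membered ring closure. Over-reduction of the carbinol carbon to a methyl group is a second possibility.
- Fallback: it sets out from 10 and returns at 12, so the carbinol and the oxidation of step 7 are both avoided.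
- Saponification (LiOH, THF–H2O) would give 3-[bis(1H-indol-3-yl)methyl]-1H-indole-2-carboxylic acid F4.
- Amide coupling with N,O-dimethylhydroxylamine hydrochloride (EDC·HCl, HOBt, iPr2NEt, DMF) would give the Weinreb amide 3-[bis(1H-indol-3-yl)methyl]-N-methoxy-N-methyl-1H-indole-2-carboxamide F5.
- Reduction of F5 with excess LiAlH4 in THF at −78 to 0 °C should stop at the chelated tetrahedral adduct and release 12 on a neutral aqueous quench.

**Step 1.**
- What may go wrong: the twisted, electron-poor ketone may enolise slowly, the aldehyde may be over-oxidised to the carboxylic acid level, and colloidal selenium carried forward would poison the Pd/C of step 3.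
- Fallback: it sets out from 1 and returns at 2, using a selenium-free halogenation and Kornblum oxidation sequence.
- α-Bromination (CuBr2, EtOAc, reflux) would give 2-bromo-1-(2-nitrophenyl)ethan-1-one F6.
- Dissolving F6 in DMSO with NaHCO3 at rt to 50 °C should displace bromide by the sulfoxide oxygen and collapse to glyoxal 2.

## Further compounds

F1 | step 5 | ethyl 1H-indole-2-carboxylate (bought) | CCOC(=O)c1cc2ccccc2[nH]1
F2 | step 5 | ethyl 3-formyl-1H-indole-2-carboxylate | CCOC(=O)c1[nH]c2ccccc2c1C=O
F3 | step 5 | ethyl 3-[hydroxy(1H-indol-3-yl)methyl]-1H-indole-2-carboxylate (racemic, not isolated) | CCOC(=O)c1[nH]c2ccccc2c1C(O)c1c[nH]c2ccccc12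
F4 | step 6 | 3-[bis(1H-indol-3-yl)methyl]-1H-indole-2-carboxylic acid | OC(=O)c1[nH]c2ccccc2c1C(c1c[nH]c2ccccc12)c1c[nH]c2ccccc12
F5 | step 6 | 3-[bis(1H-indol-3-yl)methyl]-N-methoxy-N-methyl-1H-indole-2-carboxamide | CON(C)C(=O)c1[nH]c2ccccc2c1C(c1c[nH]c2ccccc12)c1c[nH]c2ccccc12
F6 | step 1 | 2-bromo-1-(2-nitrophenyl)ethan-1-one | O=C(CBr)c1ccccc1[N+](=O)[O-]
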